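In a one-step world each coupling partner takes one left-handed substrate, and the end of a flask is a subtraction.

margin = c(coupling partner) − c(left-handed substrate) = 0.480 M − 0.40 M = 0.0800 M

Keep this margin, the coupling partner charged beyond the left-handed substrate. In that world its sign names the limiting reagent, and control changes hands where it crosses zero.

| flask | left-handed substrate | right-handed substrate | coupling partner | precatalyst | remark | time |
|---|---|---|---|---|---|---|
| eta | 0.27 M | 0.27 M | 0.48 M (fed, over 40 min) | 0.40 mM | run made earlier; the fed solution adds 0.10 times the starting volume |  |
| zeta | 0.60 M | 0.60 M | 0.48 M (fed, over 40 min) | 0.40 mM | run made earlier; the fed solution adds 0.10 times the starting volume |  |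
| epsilon | 0.40 M | 0.40 M | 0.48 M (fed, over 40 min) | 0.60 mM | run made earlier; the fed solution adds 0.10 times the starting volume |  |
| flask | 0.40 M | 0.40 M | 0.480 M (fed, over 40 min) | 0.40 mM | the fed solution adds 0.10 times the starting volume | 20 h |

| run | time / h | left-handed substrate / % | right-handed substrate / % |
|---|---|---|---|
| eta | 2.50 | 24 | 47 |
| eta | 5.00 | 14 | 50 |
| eta | 6.00 | 10 | 50 |
| eta | 10.0 | 5 | 51 |
| eta | 12.0 | 3 | 50 |
| eta | 15.0 | 1 | 50 |
| zeta | 2.50 | 29 | 49 |
| zeta | 5.00 | 20 | 48 |
| zeta | 6.00 | 20 | 51 |
| zeta | 10.0 | 14 | 49 |
| zeta | 12.0 | 13 | 50 |
| zeta | 15.0 | 10 | 47 |
| epsilon | 3.00 | 19 | 49 |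
| epsilon | 6.00 | 9 | 51 |
| epsilon | 10.0 | 6 | 49 |
| epsilon | 12.0 | 8 | 49 |
| epsilon | 15.0 | 1 | 50 |

(readings scatter by 1.5 percentage points)

- catalyst is single-handed; left-handed substrate and right-handed substrate are mirror images of each other, charged as a racemate, each of them at the stated concentration
- charges are per starting volume, the dose included; the dosed solution carries all of it
- an excess is the difference of the two amounts in percent of their sum
- an excess is below zero if the other one leads

* part of the left-handed substrate and right-handed substrate charged together that has reacted at 20 h
* excess of left-handed product over right-handed product in the product at 20 h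
* excess of right-handed substrate over left-handed substrate among what is left of the two at 20 h

You take over a flask with each substrate at 0.40 M, precatalyst at 0.40 mM, and coupling partner dosed over 40 min. The earlier runs lie on both sides of the crossing. Zeta has a margin of −0.120 M, so its left-handed substrate should stop at

floor = (c(left-handed substrate) − c(coupling partner)) / (2 c(left-handed substrate)) = 10.0%

of the pair, and it read 10% at 15.0 h. Eta, with a margin of 0.210 M, read 1% at 15.0 h.

Your flask sits on eta's side, with a smaller margin. So at 20 h I expect its left-handed substrate low but not nil, and its coupling partner falling towards 16.7% of its charge. Don't top up the partner: the charge covers the left-handed substrate, and a surplus can go on to the right-handed substrate you want to keep.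

The forecast gave c 47.2%, eP 98.7% and eS 88.5%, reading zeta's stop as “exactly where the partner runs out”.

The flask gives c 48.2%, eP 96.5% and eS 89.9%.

    precatalyst ⇌ catalyst (K = 20.0, k = 0.0128 min⁻¹)
    2 catalyst ⇌ resting dimer, settled at all times (K = 8260 M⁻¹)
    coupling partner + catalyst + left-handed substrate → catalyst + left-handed product (k = 145 M⁻² min⁻¹)
    coupling partner + catalyst + right-handed substrate → catalyst + right-handed product (k = 0.832 M⁻² min⁻¹)

At 20.0 h this flask holds 65.4% of the catalyst charged as resting dimer, its resting state. The subtraction stands anyway. Margin plus left-handed substrate remaining, minus right-handed product, gives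

coupling partner = 19.6% of its charge

against 20% in the flask. The neighbour charged with 0.19 M of coupling partner has a margin of −0.210 M, which puts its floor at 26.2%, and its left-handed substrate ends at 26.7%.

The data stem from a simulated flask with constants of no real substance; the scatter is artificial.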